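The labdane is cut at C2–C3 of ring A. Ring B (C5–C10, with the C8 methyl, the C7=C8 alkene and C5) is the six-membered ring of (R)-carvone, whose isopropenyl group becomes C3, C4 and C19. The precursor is a carvone-derived 2-substituted methyl acrylate on C5 that carries, trans to it on the quaternary C10, a propanoic N-hydroxyphthalimide ester. Reductive decarboxylation releases a primary C2 radical that adds to the acrylate CH2 (C3) in one operation, closing ring A on the preset trans C5-H/C10-methyl pair and leaving a C9 ketone and a C4 ester for the C9 side chain and the C4 quaternary centre.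

Key step: step 10

Remark on numbering: labdane numbering is used for all intermediates and β is the face of the C10 methyl; the target is read as (4S,5R,9S,10R)-19-angeloyloxylabda-7,13Z-dien-15-oic acid, with 5-H and 9-H α and the CH2O carbon C19 β and axial.

Remark on the arm at C10: the C1–C2–CO2 arm is introduced as a propargyl group and oxidised later, because the cross-conjugated dienolate of a 6-alkylcarvone and an acrylate are expected to continue, by a second intramolecular Michael addition onto C7, to a bicyclo[2.2.2]octanone.

Remark on C4: compound 15 should form as a mixture of C4 epimers; the equatorial ester is drawn, and either epimer serves because C4 is planarised again in step 12.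

Step 1
Reactants: 1 (R)-(−)-carvone
Product: 3 trans-6-methylcarvone, via lithium dienolate 2 (not isolated)
Conditions: LiN(iPr)2, THF, −78 °C; MeI, −78 → 0 °C
Reagents that add atoms: iodomethane, CI
Why: Kinetic deprotonation at the α' carbon (the future C10) gives the cross-conjugated lithium dienolate, and its C-alkylation with MeI (enolate alkylation) installs the future C20 methyl, the configuration of the new centre being irrelevant because it is planarised again in step 2.

Step 2
Reactants: 3 trans-6-methylcarvone; 4 propargyl bromide
Product: 6 propargylated 6-methylcarvone, via lithium dienolate 5 (not isolated)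
Conditions: LiN(iPr)2, THF, −78 → −20 °C; propargyl bromide, DMPU, −78 °C → rt
Reagents that add atoms: none
Why: Enolate alkylation in which the activated propargylic bromide should approach the trisubstituted dienolate on the face opposite the adjacent isopropenyl group, so that the quaternary C10 is formed with its methyl cis and its three-carbon arm trans to the C5 substituent, the relationship a trans ring fusion requires.

Step 3
Reactants: 6 propargylated 6-methylcarvone
Product: 7 allylic chloride
Conditions: Ca(OCl)2, CO2 (dry ice), CH2Cl2/H2O, 0 °C
Reagents that add atoms: calcium hypochlorite, [Ca+2].[O-]Cl.[O-]Cl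
Why: Ene-type allylic chlorination by HOCl made in the flask should attack only the electron-rich 1,1-disubstituted isopropenyl alkene (the enone alkene is electron-poor and the alkyne is slow) and take hydrogen from the methyl group, so chlorine ends on the future C19 and the C5 stereocentre is untouched.

Step 4
Reactants: 7 allylic chloride
Product: 8 enal
Conditions: N-methylmorpholine N-oxide, NaHCO3, KI (cat.), MeCN, rt → 45 °C
Reagents that add atoms: N-methylmorpholine N-oxide, C[N+]1([O-])CCOCC1
Why: Amine N-oxide oxidation of an allylic halide (a Kornblum-type oxidation), in which O-alkylation of the N-oxide is followed by elimination of N-methylmorpholine, should give the 2-substituted acrolein under conditions too mild to epimerise C5.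

Step 5
Reactants: 8 enal
Product: 9 acrylic acid
Conditions: NaClO2, NaH2PO4, 2-methylbut-2-ene, t-BuOH/H2O, 0 °C → rt
Reagents that add atoms: sodium chlorite, [Na+].[O-]Cl=O
Why: Pinnick oxidation is the standard conversion of a conjugated aldehyde into the acid, and 2-methylbut-2-ene consumes the HOCl so that the enone, the alkyne and the acrylic alkene are left alone.

Step 6
Reactants: 9 acrylic acid
Product: 10 methyl acrylate alkyne
Conditions: MeI, K2CO3, DMF, rt
Reagents that add atoms: iodomethane, CI
Why: O-Alkylation of the carboxylate (SN2 on MeI) gives the methyl ester that serves as radical acceptor and later as C19, and the weak base leaves the terminal alkyne and the ketone, whose α' carbon is quaternary, untouched.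

Step 7
Reactants: 10 methyl acrylate alkyne
Product: 11 aldehyde
Conditions: CpRu(MeCN)3PF6 (5 mol %), 5,5'-bis(trifluoromethyl)-2,2'-bipyridine (5 mol %), NMP/H2O 4:1, 25 → 50 °C
Reagents that add atoms: water, O
Why: Ruthenium-catalysed anti-Markovnikov hydration of a terminal alkyne (through a ruthenium vinylidene) places oxygen on the terminal carbon under neutral conditions, which should give the C10–CH2–CH2–CHO arm and leave acrylate, enone and ester alone.

Step 8
Reactants: 11 aldehyde
Product: 12 carboxylic acid
Conditions: NaClO2, NaH2PO4, 2-methylbut-2-ene, t-BuOH/H2O, 0 °C → rt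
Reagents that add atoms: sodium chlorite, [Na+].[O-]Cl=O
Why: Pinnick oxidation converts the aliphatic aldehyde into the acid without base, so neither the acrylate nor the enone is exposed to an enolate at C2.

Step 9
Reactants: 12 carboxylic acid; 13 N-hydroxyphthalimide
Product: 14 N-hydroxyphthalimide ester
Conditions: N,N'-diisopropylcarbodiimide, DMAP (cat.), CH2Cl2, 0 °C → rt
Reagents that add atoms: none
Why: Carbodiimide (Steglich-type) esterification of the only free acid gives the redox-active N-acyloxyphthalimide, the acrylate methyl ester being inert under these conditions.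

Step 10
Reactants: 14 N-hydroxyphthalimide ester
Product: 15 trans-fused bicyclic keto ester
Conditions: Ru(bpy)3Cl2 (1 mol %), Hantzsch ester (1.5 equiv), CH2Cl2 (0.01 M, degassed), blue LEDs (450 nm), rt
Reagents that add atoms: none
Why: Single-electron reduction of the N-acyloxyphthalimide by the photoreduced ruthenium catalyst (Hantzsch ester as terminal reductant) fragments it to phthalimide anion, CO2 and the primary C2 radical, which adds to C3, the unsubstituted terminus of the 2-substituted acrylate, and the resulting tertiary α-ester radical at C4 is quenched by hydrogen-atom transfer from the Hantzsch ester. The closest known reaction type is the decarboxylative Giese addition of redox-active esters, run here intramolecularly. Ring A is closed in the 6-endo-trig mode, and because the C10 arm and the C5 acrylate are trans and both pseudo-equatorial on ring B, the new ring can only be trans-fused, with 5-H α and the C10 methyl β. The new centre C4 is set by the face of the planar ester radical that receives hydrogen and is not relied on, since base in step 11 should leave the equatorial ester and step 12 planarises C4 again. The step needs 6-endo over 5-exo closure and ring closure ahead of hydrogen transfer to the primary radical; the first is secured by polarity and sterics (a nucleophilic alkyl radical attacks the CH2 end and gives a stabilised radical, whereas 5-exo attack would hit the fully substituted C4) and the second by high dilution. Addition to the ring enone at C7 would need a boat-like bicyclo[2.2.2] transition state and should not compete.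

Step 11
Reactants: 15 trans-fused bicyclic keto ester
Product: 16 diene ester
Conditions: Ph3PCH3Br, KOt-Bu, toluene, rt → 90 °C
Reagents that add atoms: methyltriphenylphosphonium bromide, C[P+](c1ccccc1)(c1ccccc1)c1ccccc1.[Br-]
Why: Wittig methylenation with the salt-free ylide at elevated temperature is the established answer to a ketone flanked by a quaternary carbon, the quaternary C10 rules out α'-enolisation, the secondary ester is attacked far more slowly than the ketone, and the basic medium should leave C4 as the equatorial ester.

Step 12
Reactants: 16 diene ester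
Product: 18 quaternary ester, via lithium ester enolate 17 (not isolated)
Conditions: LiN(iPr)2, THF, −78 → −20 °C; MeI, DMPU, −78 → 0 °C
Reagents that add atoms: iodomethane, CI
Why: Ester enolate alkylation in which MeI should approach the exocyclic C4 enolate from the equatorial α face because the axial β face is blocked by the 1,3-diaxial C10 methyl, which makes the new methyl C18 (4α) and leaves the ester axial as C19 (4S), the outcome known for C4 ester enolates of 10β-methyl trans-decalins.

Step 13
Reactants: 18 quaternary ester
Product: 20 hydroxy ester, via B-alkyl-9-BBN 19 (not isolated)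
Conditions: 9-BBN, THF, 0 °C → rt; NaOH, H2O2, H2O, 0 °C → rt
Reagents that add atoms: hydrogen peroxide, OO
Why: Hydroboration–oxidation in which 9-BBN should add only to the exocyclic 1,1-disubstituted C9=C11 bond of the s-trans-locked diene, with boron on C11 and hydrogen delivered to C9 from the α face opposite the axial C10 methyl, so that C9 is set as 9α-H with the CH2OH arm β (9S) while the hindered axial ester survives the alkaline peroxide.

Step 14
Reactants: 20 hydroxy ester
Product: 21 aldehyde ester
Conditions: Dess–Martin periodinane, NaHCO3, CH2Cl2, 0 °C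
Reagents that add atoms: none
Why: Dess–Martin oxidation under buffered, non-basic conditions should give the β,γ-unsaturated aldehyde without epimerising C9 or drawing the C7=C8 alkene into conjugation.

Step 15
Reactants: 21 aldehyde ester
Product: 22 vinyl ester
Conditions: Ph3PCH3Br, KN(SiMe3)2, THF, −78 → 0 °C
Reagents that add atoms: methyltriphenylphosphonium bromide, C[P+](c1ccccc1)(c1ccccc1)c1ccccc1.[Br-]
Why: Wittig methylenation at low temperature, where addition of the unstabilised ylide to the aldehyde is much faster than α-deprotonation, should convert the formyl group into the C11=C12 vinyl group with C9 and the alkene position intact.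

Step 16
Reactants: 22 vinyl ester
Product: 23 C19 alcohol
Conditions: LiAlH4, THF, 0 → 40 °C
Reagents that add atoms: none
Why: Hydride reduction of the hindered axial methyl ester with LiAlH4 gives the primary C19 alcohol, the isolated alkenes being inert to the reagent.

Step 17
Reactants: 23 C19 alcohol; 24 angelic acid
Product: 26 angelate, via mixed anhydride 25 (not isolated)
Conditions: angelic acid, 2,4,6-trichlorobenzoyl chloride, Et3N, toluene, rt; then 23, 80 °C
Reagents that add atoms: none
Why: Yamaguchi-type mixed-anhydride esterification in which the alcohol attacks the less hindered angeloyl carbonyl, run without a nucleophilic catalyst so that the Z alkene of the angelate should not isomerise to the tiglate.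

Step 18
Reactants: 27 but-2-ynoic acid
Product: 28 (Z)-3-iodobut-2-enoic acid
Conditions: NaI, AcOH, 110 °C
Reagents that add atoms: sodium iodide, [Na+].[I-]
Why: Hydroiodination of the ynoic acid by conjugate addition of iodide and anti protonation gives the β-iodo acid with iodine cis to the carboxyl group, the geometry needed for 13Z.

Step 19
Reactants: 28 (Z)-3-iodobut-2-enoic acid; 29 2-(trimethylsilyl)ethanol
Product: 30 2-(trimethylsilyl)ethyl (Z)-3-iodobut-2-enoate
Conditions: PPh3, DIAD, THF, 0 °C → rt
Reagents that add atoms: none
Why: Mitsunobu esterification activates the primary alcohol towards the carboxylate and so should esterify the acid without disturbing the (Z)-iodoalkene.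

Step 20
Reactants: 26 angelate; 30 2-(trimethylsilyl)ethyl (Z)-3-iodobut-2-enoate
Product: 32 coupled silylethyl ester, via B-alkyl-9-BBN 31 (not isolated)
Conditions: 9-BBN, THF, rt; then 30, Pd(dppf)Cl2 (5 mol %), AsPh3 (10 mol %), K3PO4 (aq), DMF, rt → 40 °C
Reagents that add atoms: none
Why: B-alkyl Suzuki–Miyaura coupling in which 9-BBN adds anti-Markovnikov to the monosubstituted vinyl group only (boron on C12) and the alkylborane couples with the (Z)-iodoenoate with retention of alkene geometry, so that C12 ends cis to the ester carbon C15 (13Z).

Step 21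
Reactants: 32 coupled silylethyl ester
Product: 33 target acid CNP0249147.1
Conditions: Bu4NF, THF, 0 °C → rt; then 0.5 M HCl (aq), 0 °C
Reagents that add atoms: none
Why: Fluoride-induced β-elimination of the 2-(trimethylsilyl)ethyl ester frees the C15 acid under conditions that should leave the hindered angelate and both Z alkenes untouched.

Compound list
1 | (R)-(−)-carvone, (5R)-2-methyl-5-(prop-1-en-2-yl)cyclohex-2-en-1-one | CC(=C)[C@@H]1CC=C(C)C(=O)C1 | starting material
2 | cross-conjugated lithium dienolate of 1 (O–Li on C1, C1=C6 and C2=C3 double bonds) | CC(=C)[C@@H]1CC=C(C)C(O[Li])=C1 | intermediate (not isolated)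
3 | trans-6-methylcarvone, (5R,6S)-2,6-dimethyl-5-(prop-1-en-2-yl)cyclohex-2-en-1-one (any cis epimer converges in step 2) | CC(=C)[C@@H]1CC=C(C)C(=O)[C@H]1C | intermediate
4 | propargyl bromide (3-bromoprop-1-yne) | BrCC#C | starting material
5 | lithium dienolate of 3 (O–Li on C1, C1=C6 and C2=C3 double bonds) | CC(=C)[C@@H]1CC=C(C)C(O[Li])=C1C | intermediate (not isolated)
6 | (5S,6S)-2,6-dimethyl-5-(prop-1-en-2-yl)-6-(prop-2-yn-1-yl)cyclohex-2-en-1-one; 6-methyl cis and 6-propargyl trans to the isopropenyl group | CC(=C)[C@@H]1CC=C(C)C(=O)[C@@]1(C)CC#C | intermediate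
7 | allylic chloride: 5-(3-chloroprop-1-en-2-yl)-2,6-dimethyl-6-(prop-2-yn-1-yl)cyclohex-2-en-1-one, ring configuration as in 6 | ClCC(=C)[C@@H]1CC=C(C)C(=O)[C@@]1(C)CC#C | intermediate
8 | enal: 2-[2,4-dimethyl-3-oxo-2-(prop-2-yn-1-yl)cyclohex-4-en-1-yl]prop-2-enal, ring configuration as in 6 | O=CC(=C)[C@@H]1CC=C(C)C(=O)[C@@]1(C)CC#C | intermediate
9 | acrylic acid: 2-[2,4-dimethyl-3-oxo-2-(prop-2-yn-1-yl)cyclohex-4-en-1-yl]prop-2-enoic acid, ring configuration as in 6 | OC(=O)C(=C)[C@@H]1CC=C(C)C(=O)[C@@]1(C)CC#C | intermediate
10 | methyl ester of 9 | COC(=O)C(=C)[C@@H]1CC=C(C)C(=O)[C@@]1(C)CC#C | intermediate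
11 | aldehyde: methyl 2-[2,4-dimethyl-3-oxo-2-(3-oxopropyl)cyclohex-4-en-1-yl]prop-2-enoate, ring configuration as in 6 | COC(=O)C(=C)[C@@H]1CC=C(C)C(=O)[C@@]1(C)CCC=O | intermediate
12 | acid: 3-[6-(3-methoxy-3-oxoprop-1-en-2-yl)-1,3-dimethyl-2-oxocyclohex-3-en-1-yl]propanoic acid, ring configuration as in 6 | COC(=O)C(=C)[C@@H]1CC=C(C)C(=O)[C@@]1(C)CCC(=O)O | intermediate
13 | N-hydroxyphthalimide | ON1C(=O)c2ccccc2C1=O | starting material
14 | N-hydroxyphthalimide ester of 12 (acrylate on C5 trans to the propanoate arm on C10, C10 methyl cis to the acrylate) | COC(=O)C(=C)[C@@H]1CC=C(C)C(=O)[C@@]1(C)CCC(=O)ON2C(=O)c3ccccc3C2=O | intermediate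
15 | trans-fused methyl 4a,6-dimethyl-5-oxo-1,2,3,4,4a,5,8,8a-octahydronaphthalene-1-carboxylate (labdane numbering: C4 ester, 7-en-9-one, 5α-H, 10β-CH3; C4 epimers, 4α-ester drawn) | COC(=O)[C@@H]1CCC[C@]2(C)C(=O)C(C)=CC[C@@H]12 | intermediate
16 | diene ester: the 9-methylene analogue of 15 (7,9(11)-diene, 4α-ester) | COC(=O)[C@@H]1CCC[C@]2(C)C(=C)C(C)=CC[C@@H]12 | intermediate
17 | lithium ester enolate of 16 (C4=C19 enolate double bond) | COC(O[Li])=C1CCC[C@]2(C)C(=C)C(C)=CC[C@@H]12 | intermediate (not isolated)
18 | quaternary ester: 4α-methyl, 4β-(axial) methoxycarbonyl, 7,9(11)-diene, 5α-H, 10β-CH3 | COC(=O)[C@@]1(C)CCC[C@]2(C)C(=C)C(C)=CC[C@@H]12 | intermediate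
19 | B-alkyl-9-BBN: 9-borabicyclo[3.3.1]nonan-9-yl on C11, 9α-H | COC(=O)[C@@]1(C)CCC[C@]2(C)[C@@H](CB3C4CCCC3CCC4)C(C)=CC[C@@H]12 | intermediate (not isolated)
20 | hydroxy ester: 9β-CH2OH (C11 alcohol), 9α-H, 7-ene, C19 methyl ester | COC(=O)[C@@]1(C)CCC[C@]2(C)[C@@H](CO)C(C)=CC[C@@H]12 | intermediate
21 | aldehyde ester: 9β-CHO, 9α-H, 7-ene, C19 methyl ester | COC(=O)[C@@]1(C)CCC[C@]2(C)[C@@H](C=O)C(C)=CC[C@@H]12 | intermediate
22 | vinyl ester: 9β-vinyl (C11=C12), 9α-H, 7-ene, C19 methyl ester | COC(=O)[C@@]1(C)CCC[C@]2(C)[C@@H](C=C)C(C)=CC[C@@H]12 | intermediate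
23 | C19 alcohol: 4β-CH2OH, 4α-CH3, 9β-vinyl, 7-ene | OC[C@@]1(C)CCC[C@]2(C)[C@@H](C=C)C(C)=CC[C@@H]12 | intermediate
24 | angelic acid, (Z)-2-methylbut-2-enoic acid | C/C=C(/C)C(=O)O | starting material
25 | angelic 2,4,6-trichlorobenzoic mixed anhydride | C/C=C(/C)C(=O)OC(=O)c1c(Cl)cc(Cl)cc1Cl | intermediate (not isolated)
26 | angelate of 23 (C19 O-angeloyl, 9β-vinyl, 7-ene) | C/C=C(/C)C(=O)OC[C@@]1(C)CCC[C@]2(C)[C@@H](C=C)C(C)=CC[C@@H]12 | intermediate
27 | but-2-ynoic acid | CC#CC(=O)O | starting material
28 | (Z)-3-iodobut-2-enoic acid (iodine cis to the carboxyl group) | C/C(I)=C/C(=O)O | intermediate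
29 | 2-(trimethylsilyl)ethanol | C[Si](C)(C)CCO | starting material
30 | 2-(trimethylsilyl)ethyl (Z)-3-iodobut-2-enoate | C/C(I)=C/C(=O)OCC[Si](C)(C)C | intermediate
31 | B-alkyl-9-BBN from 26: 9-borabicyclo[3.3.1]nonan-9-yl on C12 | C/C=C(/C)C(=O)OC[C@@]1(C)CCC[C@]2(C)[C@@H](CCB3C4CCCC3CCC4)C(C)=CC[C@@H]12 | intermediate (not isolated)
32 | 2-(trimethylsilyl)ethyl (4S,5R,9S,10R)-19-angeloyloxylabda-7,13Z-dien-15-oate | C/C=C(/C)C(=O)OC[C@@]1(C)CCC[C@]2(C)[C@@H](CC/C(C)=C\C(=O)OCC[Si](C)(C)C)C(C)=CC[C@@H]12 | intermediate
33 | CNP0249147.1, (4S,5R,9S,10R)-19-angeloyloxylabda-7,13Z-dien-15-oic acid | C/C=C(/C)C(=O)OC[C@@]1(C)CCC[C@]2(C)[C@@H](CC/C(C)=C\C(=O)O)C(C)=CC[C@@H]12 | target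

Total step count: 21 steps. Longest linear sequence: 19 steps (steps 1–17, 20 and 21); steps 18 and 19 make the side-chain iodide.

Steps most likely to fail

Step 10. The primary C2 radical may be quenched by hydrogen transfer (from the Hantzsch ester, or internally from the allylic C6–H) before it closes ring A, which would give acyclic reduced material. The fallback sets out from acid 12: iododecarboxylation with PhI(OAc)2 and I2 under visible light should give the primary iodide F1. Slow addition of Bu3SnH with AIBN in benzene at 80 °C then runs the same C2–C3 closure as a halogen-abstraction chain, in which the hydrogen donor is kept at a low stationary concentration, and returns to 15.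

Step 11. Carbonyl addition at the hindered, conjugated C9 ketone may be slow, and deprotonation at C6 to the dienolate may then stall the olefination. The fallback sets out from 15 and replaces the ylide by a Peterson olefination: Me3SiCH2Li with CeCl3 in THF at −78 °C should add to C9 from the α face, selectively over the ester, to give the β-hydroxysilane F2. KH in THF should then bring about syn-elimination and return to diene 16.

Step 4. Displacement of the allylic chloride by the N-oxide may be sluggish, and the electrophilic 2-substituted acrolein may be lost to conjugate addition of the amine that is released. The fallback sets out from 7 and goes through oxygen substitution and alcohol oxidation: KOAc with Bu4NI (cat.) in DMF should give the allylic acetate F3, K2CO3 in MeOH the allylic alcohol F4, and MnO2 in CH2Cl2 should oxidise the allylic alcohol to enal 8, where the route is rejoined.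

Further compounds
F1 | step 10 | primary iodide, methyl 2-[2-(2-iodoethyl)-2,4-dimethyl-3-oxocyclohex-4-en-1-yl]prop-2-enoate, ring configuration as in 14 | COC(=O)C(=C)[C@@H]1CC=C(C)C(=O)[C@@]1(C)CCI
F2 | step 11 | β-hydroxysilane, 9β-hydroxy-9α-(trimethylsilylmethyl) adduct of 15 | COC(=O)[C@@H]1CCC[C@]2(C)[C@](O)(C[Si](C)(C)C)C(C)=CC[C@@H]12
F3 | step 4 | allylic acetate, the CH2Cl of 7 replaced by CH2OAc | CC(=O)OCC(=C)[C@@H]1CC=C(C)C(=O)[C@@]1(C)CC#C
F4 | step 4 | allylic alcohol, the CH2Cl of 7 replaced by CH2OH | OCC(=C)[C@@H]1CC=C(C)C(=O)[C@@]1(C)CC#C
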